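**Strategy.** Both hexasubstituted carbocycles are grown from one chiral α-diazo enone by two Danheiser benzannulations on a Roche-ester linchpin that carries the bridging stereocenter. The second benzannulation is the key step. A vinylketene and the siloxyalkyne that already holds ring B undergo [2+2] cycloaddition, 4π opening and 6π electrocyclization. This closes ring A by joining the ketene carbon (C8, the later ring-A carbonyl) to the methylidene carbon (C8a, which later carries the exocyclic C1H=), and it unites both halves. The step exploits the fact that quinone-methide ring A is a fully substituted 6,8-dioxygenated arene in disguise. ortho-Formylation at C8a and desilylation then close the pyran and reveal the quinone methide.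

Key step: step 17

Assumption: the name is read as dicitrinone H and the SMILES is taken as the structure; its two quinone-methide tautomers (C8 ketone with C6 enol as drawn, or C6 ketone with C8 enol) interconvert by proton transfer, so the compound is written in the given form.

Conventions: citrinin numbering is used for both halves (C1, O2, C3, C4, C4a, C5 to C8, C8a). Ring A is the carbocycle of the quinone-methide half, ring B the benzene ring of the dihydroisocoumarin half. TBSO = tert-butyldimethylsilyloxy, TIPSO = triisopropylsilyloxy.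

**Diazo enone (used in steps 9 and 17)**

Step 1
Reactants: 1 (R)-but-3-yn-2-ol
Product: 2 (R)-but-3-yn-2-yl methanesulfonate
Conditions: MsCl, Et3N, CH2Cl2, −78 to 0 °C
Reagents that add atoms: methanesulfonyl chloride CS(=O)(=O)Cl
Why: O-Sulfonylation of the secondary alcohol leaves the stereocenter untouched and supplies the leaving group for the propargylation.

Step 2
Reactants: 2 (R)-but-3-yn-2-yl methanesulfonate; 3 acetaldehyde
Product: 5 (2R,3S)-3-methylpent-4-yn-2-ol, via allenylzinc 4 (not isolated)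
Conditions: Pd(OAc)2 (5 mol %), PPh3 (5 mol %), Et2Zn (3 equiv), THF, −78 to −20 °C; aq. NH4Cl
Reagents that add atoms: none
Why: Marshall propargylation: anti SN2′ palladation of the mesylate and transmetalation should give the axially chiral allenylzinc, whose cyclic SE2′ addition transfers the axial chirality to C3 (net inversion of the mesylate carbon) and sets C2 anti through a chair-like transition state with the aldehyde methyl group equatorial.

Step 3
Reactants: 5 (2R,3S)-3-methylpent-4-yn-2-ol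
Product: 6 (3S,4R)-4-(TBSO)-3-methylpent-1-yne
Conditions: t-BuMe2SiCl, imidazole, DMF, 0 to 25 °C
Reagents that add atoms: tert-butyldimethylsilyl chloride CC(C)(C)[Si](C)(C)Cl
Why: Silylation of the secondary alcohol masks the hydroxyl that would otherwise quench the organolithium of step 5 and trap the ketene of steps 9 and 17.

Step 4
Reactants: 6 (3S,4R)-4-(TBSO)-3-methylpent-1-yne
Product: 8 (3R,4R)-2-bromo-4-(TBSO)-3-methylpent-1-ene, via alkenylborane 7 (not isolated)
Conditions: 9-bromo-9-borabicyclo[3.3.1]nonane, CH2Cl2, 0 °C; then AcOH, 0 to 25 °C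
Reagents that add atoms: 9-bromo-9-borabicyclo[3.3.1]nonane BrB1C2CCCC1CCC2
Why: Haloboration: syn, Markovnikov addition of the B–Br bond places bromine on the internal alkyne carbon, and protodeboronation with acetic acid leaves the 2-bromo-1-alkene (the descriptor at C3 changes by priority only).

Step 5
Reactants: 8 (3R,4R)-2-bromo-4-(TBSO)-3-methylpent-1-ene; 9 N-methoxy-N-methylpropanamide
Product: 11 (5S,6R)-6-(TBSO)-5-methyl-4-methylideneheptan-3-one, via alkenyllithium 10 (not isolated)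
Conditions: t-BuLi (2.1 equiv), Et2O, −78 °C; then 9, −78 to 0 °C; aq. NH4Cl
Reagents that add atoms: none
Why: Bromine–lithium exchange gives the alkenyllithium, which acylates the Weinreb amide once through a stable chelated tetrahedral adduct (Weinreb ketone synthesis); the silyloxy group is γ to lithium, so β-elimination is not possible.

Step 6
Reactants: 11 (5S,6R)-6-(TBSO)-5-methyl-4-methylideneheptan-3-one
Product: 13 (5S,6R)-6-(TBSO)-2-diazo-5-methyl-4-methylideneheptan-3-one, via trifluoroacetyl diketone 12 (not isolated)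
Conditions: LiN(SiMe3)2, THF, −78 °C; CF3CO2CH2CF3; then MsN3, Et3N, H2O, MeCN, 25 °C
Reagents that add atoms: methanesulfonyl azide CS(=O)(=O)N=[N+]=[N-]
Why: Danheiser detrifluoroacetylative diazo transfer: the kinetic α′-enolate (the only α-hydrogens are on the ethyl side) is trifluoroacetylated and the activated diketone undergoes Regitz diazo transfer with loss of the trifluoroacetyl group, without touching the enone or the allylic stereocenter.

**Linchpin**

Step 7
Reactants: 14 methyl (S)-3-hydroxy-2-methylpropanoate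
Product: 15 methyl (S)-3-(TBSO)-2-methylpropanoate
Conditions: t-BuMe2SiCl, imidazole, CH2Cl2, 25 °C
Reagents that add atoms: tert-butyldimethylsilyl chloride CC(C)(C)[Si](C)(C)Cl
Why: Silylation of the primary alcohol of the Roche ester under imidazole conditions does not affect the α-stereocenter, which later becomes the bridging carbon.

Step 8
Reactants: 15 methyl (S)-3-(TBSO)-2-methylpropanoate
Product: 17 (R)-4-(TBSO)-3-methyl-1-(TIPSO)but-1-yne, via lithium ynolate 16 (not isolated)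
Conditions: CH2Br2, lithium 2,2,6,6-tetramethylpiperidide, THF, −78 °C; LiN(SiMe3)2; n-BuLi, −78 to 25 °C; then i-Pr3SiCl, −78 to 25 °C
Reagents that add atoms: dibromomethane BrCBr; triisopropylsilyl chloride CC(C)[Si](Cl)(C(C)C)C(C)C
Why: Kowalski ester homologation: addition of LiCHBr2 to the ester, enolization and bromine–lithium exchange trigger the carbenoid 1,2-shift of the sec-alkyl group with retention to the lithium ynolate, which the bulky silyl chloride traps on oxygen.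

**Ring B**

Step 9
Reactants: 13 (5S,6R)-6-(TBSO)-2-diazo-5-methyl-4-methylideneheptan-3-one; 17 (R)-4-(TBSO)-3-methyl-1-(TIPSO)but-1-yne
Product: 21 2-[(2R)-1-(TBSO)propan-2-yl]-5-[(2S,3R)-3-(TBSO)butan-2-yl]-4-methyl-3-(TIPSO)phenol, via vinylketene 18 (not isolated), via vinylcyclobutenone 19 (not isolated), via dienylketene 20 (not isolated)
Conditions: hν (300 nm), ClCH2CH2Cl, 25 °C; then 80 °C
Reagents that add atoms: none
Why: Danheiser benzannulation (diazo ketone variant): photochemical Wolff rearrangement to the vinylketene, regioselective [2+2] cycloaddition with the siloxyalkyne, 4π ring opening and 6π electrocyclization should build the pentasubstituted phenol that becomes ring B with every substituent in place, and no stereocenter is formed or touched.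

Step 10
Reactants: 21 2-[(2R)-1-(TBSO)propan-2-yl]-5-[(2S,3R)-3-(TBSO)butan-2-yl]-4-methyl-3-(TIPSO)phenol
Product: 22 3-[(2R)-1-(TBSO)propan-2-yl]-6-[(2S,3R)-3-(TBSO)butan-2-yl]-2-hydroxy-5-methyl-4-(TIPSO)benzaldehyde
Conditions: MgCl2, Et3N, (CH2O)n, MeCN, 80 °C
Reagents that add atoms: paraformaldehyde (as formaldehyde) C=O
Why: Casnati–Skattebøl ortho-formylation: the magnesium phenoxide directs formaldehyde to the only free ring position (C8a, ortho to the hydroxyl) and a second formaldehyde oxidizes the benzylic alkoxide to the aldehyde under conditions that spare silyl ethers.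

Step 11
Reactants: 22 3-[(2R)-1-(TBSO)propan-2-yl]-6-[(2S,3R)-3-(TBSO)butan-2-yl]-2-hydroxy-5-methyl-4-(TIPSO)benzaldehyde
Product: 23 3-[(2R)-1-(TBSO)propan-2-yl]-6-[(2S,3R)-3-(TBSO)butan-2-yl]-5-methyl-2,4-bis(TIPSO)benzaldehyde
Conditions: i-Pr3SiOTf, 2,6-lutidine, CH2Cl2, 0 to 25 °C
Reagents that add atoms: triisopropylsilyl trifluoromethanesulfonate CC(C)[Si](OS(=O)(=O)C(F)(F)F)(C(C)C)C(C)C
Why: O-Silylation of the hydrogen-bonded phenol with the silyl triflate protects it against the bases of steps 15 and 16 and against acylation by the ketene in step 17.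

Step 12
Reactants: 23 3-[(2R)-1-(TBSO)propan-2-yl]-6-[(2S,3R)-3-(TBSO)butan-2-yl]-5-methyl-2,4-bis(TIPSO)benzaldehyde
Product: 24 3-[(2R)-1-(TBSO)propan-2-yl]-6-[(2S,3R)-3-(TBSO)butan-2-yl]-5-methyl-2,4-bis(TIPSO)benzoic acid
Conditions: NaClO2, NaH2PO4, 2-methylbut-2-ene, t-BuOH/H2O, 25 °C
Reagents that add atoms: sodium chlorite [Na+].[O-]Cl=O
Why: Pinnick oxidation brings C1 of ring B to the lactone oxidation level; the ring has no free position for chlorination and 2-methylbut-2-ene scavenges the hypochlorite.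

Step 13
Reactants: 24 3-[(2R)-1-(TBSO)propan-2-yl]-6-[(2S,3R)-3-(TBSO)butan-2-yl]-5-methyl-2,4-bis(TIPSO)benzoic acid
Product: 26 (3R,4S)-7-[(2R)-1-hydroxypropan-2-yl]-3,4,5-trimethyl-6,8-bis(TIPSO)isochroman-1-one, via dihydroxy acid 25 (not isolated)
Conditions: camphorsulfonic acid (cat.), MeOH/CH2Cl2, 25 °C; then PhMe, 60 °C
Reagents that add atoms: none
Why: Acid-catalyzed methanolysis removes the two alkyl silyl ethers while the aryl silyl ethers survive, and the 2-(2-hydroxyalkyl)benzoic acid closes the six-membered lactone (Fischer lactonization) with retention at C3 because the C3–O bond is not broken; the primary hydroxyl is meta to the carboxyl and cannot lactonize.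

Step 14
Reactants: 26 (3R,4S)-7-[(2R)-1-hydroxypropan-2-yl]-3,4,5-trimethyl-6,8-bis(TIPSO)isochroman-1-one
Product: 27 (2R)-2-[(3R,4S)-3,4,5-trimethyl-1-oxo-6,8-bis(TIPSO)isochroman-7-yl]propanal
Conditions: Dess–Martin periodinane, NaHCO3, CH2Cl2, 0 to 25 °C
Reagents that add atoms: none
Why: Dess–Martin oxidation under buffered, non-basic conditions should give the α-aryl aldehyde, whose α-hydrogen is poorly acidic because the two ortho silyloxy groups twist the aryl ring out of conjugation with the enol.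

Step 15
Reactants: 27 (2R)-2-[(3R,4S)-3,4,5-trimethyl-1-oxo-6,8-bis(TIPSO)isochroman-7-yl]propanal
Product: 28 (3R,4S)-7-[(2S)-but-3-yn-2-yl]-3,4,5-trimethyl-6,8-bis(TIPSO)isochroman-1-one
Conditions: dimethyl (1-diazo-2-oxopropyl)phosphonate, K2CO3, MeOH, 0 to 25 °C
Reagents that add atoms: dimethyl (1-diazo-2-oxopropyl)phosphonate CC(=O)C(=[N+]=[N-])P(=O)(OC)OC
Why: Seyferth–Gilbert homologation with the Ohira–Bestmann reagent (addition, phosphate elimination, loss of N2 and 1,2-hydrogen shift of the alkylidene carbene) should give the terminal alkyne with the bridging stereocenter kept at low temperature (descriptor changes by priority only).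

Step 16
Reactants: 28 (3R,4S)-7-[(2S)-but-3-yn-2-yl]-3,4,5-trimethyl-6,8-bis(TIPSO)isochroman-1-one
Product: 31 (3R,4S)-3,4,5-trimethyl-6,8-bis(TIPSO)-7-[(2S)-4-(TIPSO)but-3-yn-2-yl]isochroman-1-one, via lithium acetylide 29 (not isolated), via lithium ynolate 30 (not isolated)
Conditions: LiN(SiMe3)2 (2.2 equiv), THF, −78 °C; t-BuOOH (1.1 equiv), −78 to 0 °C; then i-Pr3SiOTf, −78 °C
Reagents that add atoms: tert-butyl hydroperoxide CC(C)(C)OO; triisopropylsilyl trifluoromethanesulfonate CC(C)[Si](OS(=O)(=O)C(F)(F)F)(C(C)C)C(C)C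
Why: Julia oxidation of the lithium acetylide with lithium tert-butyl peroxide (electrophilic oxygen transfer) gives the ynolate, which the bulky silyl triflate traps on oxygen; the non-nucleophilic amide base and the hindered lactone without α-hydrogens make the conditions compatible.

**Ring A and end game**

Step 17
Reactants: 31 (3R,4S)-3,4,5-trimethyl-6,8-bis(TIPSO)-7-[(2S)-4-(TIPSO)but-3-yn-2-yl]isochroman-1-one; 13 (5S,6R)-6-(TBSO)-2-diazo-5-methyl-4-methylideneheptan-3-one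
Product: 34 (3R,4S)-7-[(1S)-1-{4-[(2S,3R)-3-(TBSO)butan-2-yl]-6-hydroxy-3-methyl-2-(TIPSO)phenyl}ethyl]-3,4,5-trimethyl-6,8-bis(TIPSO)isochroman-1-one, via vinylcyclobutenone 32 (not isolated), via dienylketene 33 (not isolated)
Conditions: 13 (1.5 equiv), hν (300 nm), ClCH2CH2Cl, 25 °C; then 80 °C
Reagents that add atoms: none
Why: Danheiser benzannulation in its diazo ketone form: light expels N2 from 13 and the alkenyl group shifts (Wolff rearrangement) to the short-lived vinylketene already met in step 9 (compound 18), whose carbonyl carbon is attacked by the nucleophilic β-carbon of siloxyalkyne 31 in a [2+2] cycloaddition to vinylcyclobutenone 32. Heating opens 32 by 4π electrocyclic ring opening to dienylketene 33, whose 6π electrocyclization joins the ketene carbon (future C8) to the terminal methylidene carbon (future C8a), and enolization of the cyclohexadienone gives phenol 34. The closest known reaction type is the benzannulation of α′-diazo enones or cyclobutenones with silyloxyalkynes to resorcinol monosilyl ethers. The only ring closed is carbocycle A, by a thermal disrotatory 6π electrocyclization of an all-carbon triene. No stereocenter is formed: the five present lie outside the reacting π system and the quaternary carbon of 32 is lost on ring opening. The step needs the regiochemistry of the [2+2] event, secured by the polarization of the ynol ether (oxygen-bearing carbon becomes C6, bridge-bearing carbon C7), and tolerance of lactone and silyl ethers, secured by neutral, reagent-free conditions.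

Step 18
Reactants: 34 (3R,4S)-7-[(1S)-1-{4-[(2S,3R)-3-(TBSO)butan-2-yl]-6-hydroxy-3-methyl-2-(TIPSO)phenyl}ethyl]-3,4,5-trimethyl-6,8-bis(TIPSO)isochroman-1-one
Product: 35 (3R,4S)-7-[(1S)-1-{4-[(2S,3R)-3-(TBSO)butan-2-yl]-5-formyl-6-hydroxy-3-methyl-2-(TIPSO)phenyl}ethyl]-3,4,5-trimethyl-6,8-bis(TIPSO)isochroman-1-one
Conditions: MgCl2, Et3N, (CH2O)n, MeCN, 80 °C
Reagents that add atoms: paraformaldehyde (as formaldehyde) C=O
Why: Casnati–Skattebøl ortho-formylation: only ring A carries a free phenol and the only aromatic C–H of the molecule (C8a) lies ortho to it, so the magnesium phenoxide should deliver the formyl carbon (the future C1) there.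

Step 19
Reactants: 35 (3R,4S)-7-[(1S)-1-{4-[(2S,3R)-3-(TBSO)butan-2-yl]-5-formyl-6-hydroxy-3-methyl-2-(TIPSO)phenyl}ethyl]-3,4,5-trimethyl-6,8-bis(TIPSO)isochroman-1-one
Product: 37 dicitrinone H, via hydroxy aldehyde 36 (not isolated)
Conditions: Bu4NF, AcOH, THF, 0 to 40 °C; then aq. HCl (pH 2), EtOAc, 25 °C
Reagents that add atoms: none
Why: Fluoride-mediated desilylation frees the C3 hydroxyl and the phenols, and hemiacetalization of the salicylaldehyde by the secondary alcohol (6-exo-trig) followed by acid-promoted dehydration should close the pyran and give the quinone methide as in citrinin syntheses, with no stereocenter affected.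

**Compound list**

1 | (R)-but-3-yn-2-ol | C#C[C@@H](C)O | starting material
2 | (R)-but-3-yn-2-yl methanesulfonate | C#C[C@@H](C)OS(C)(=O)=O | intermediate
3 | acetaldehyde | CC=O | starting material
4 | [(aS)-buta-1,2-dien-1-yl](ethyl)zinc | [H]C(C)=[C@]=C([H])[Zn]CC | intermediate (not isolated)
5 | (2R,3S)-3-methylpent-4-yn-2-ol | C#C[C@H](C)[C@@H](C)O | intermediate
6 | (3S,4R)-4-(TBSO)-3-methylpent-1-yne | C#C[C@H](C)[C@@H](C)O[Si](C)(C)C(C)(C)C | intermediate
7 | 9-[(1Z,3R,4R)-2-bromo-4-(TBSO)-3-methylpent-1-en-1-yl]-9-borabicyclo[3.3.1]nonane | Br/C(=C\B1C2CCCC1CCC2)[C@H](C)[C@@H](C)O[Si](C)(C)C(C)(C)C | intermediate (not isolated)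
8 | (3R,4R)-2-bromo-4-(TBSO)-3-methylpent-1-ene | C=C(Br)[C@H](C)[C@@H](C)O[Si](C)(C)C(C)(C)C | intermediate
9 | N-methoxy-N-methylpropanamide | CCC(=O)N(C)OC | starting material
10 | [(3S,4R)-4-(TBSO)-3-methylpent-1-en-2-yl]lithium | [Li]C(=C)[C@H](C)[C@@H](C)O[Si](C)(C)C(C)(C)C | intermediate (not isolated)
11 | (5S,6R)-6-(TBSO)-5-methyl-4-methylideneheptan-3-one | CCC(=O)C(=C)[C@H](C)[C@@H](C)O[Si](C)(C)C(C)(C)C | intermediate
12 | (6S,7R)-7-(TBSO)-1,1,1-trifluoro-3,6-dimethyl-5-methylideneoctane-2,4-dione (C3 epimers, enolizable) | CC(C(=O)C(F)(F)F)C(=O)C(=C)[C@H](C)[C@@H](C)O[Si](C)(C)C(C)(C)C | intermediate (not isolated)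
13 | (5S,6R)-6-(TBSO)-2-diazo-5-methyl-4-methylideneheptan-3-one | CC(=[N+]=[N-])C(=O)C(=C)[C@H](C)[C@@H](C)O[Si](C)(C)C(C)(C)C | intermediate
14 | methyl (S)-3-hydroxy-2-methylpropanoate | OC[C@H](C)C(=O)OC | starting material
15 | methyl (S)-3-(TBSO)-2-methylpropanoate | CC(C)(C)[Si](C)(C)OC[C@H](C)C(=O)OC | intermediate
16 | lithium (R)-4-(TBSO)-3-methylbut-1-yn-1-olate | [Li]OC#C[C@@H](C)CO[Si](C)(C)C(C)(C)C | intermediate (not isolated)
17 | (R)-4-(TBSO)-3-methyl-1-(TIPSO)but-1-yne | CC(C)[Si](C(C)C)(C(C)C)OC#C[C@@H](C)CO[Si](C)(C)C(C)(C)C | intermediate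
18 | (4S,5R)-5-(TBSO)-2,4-dimethyl-3-methylidenehex-1-en-1-one (vinylketene) | O=C=C(C)C(=C)[C@H](C)[C@@H](C)O[Si](C)(C)C(C)(C)C | intermediate (not isolated)
19 | 2-[(2R)-1-(TBSO)propan-2-yl]-4-[(3S,4R)-4-(TBSO)-3-methylpent-1-en-2-yl]-4-methyl-3-(TIPSO)cyclobut-2-en-1-one (both C4 epimers) | CC(C)(C)[Si](C)(C)OC[C@H](C)C1=C(O[Si](C(C)C)(C(C)C)C(C)C)C(C)(C(=C)[C@H](C)[C@@H](C)O[Si](C)(C)C(C)(C)C)C1=O | intermediate (not isolated)
20 | (3E,6S,7R)-7-(TBSO)-2-[(2R)-1-(TBSO)propan-2-yl]-4,6-dimethyl-5-methylidene-3-(TIPSO)octa-1,3-dien-1-one (dienylketene, ketene and vinyl arms cis) | CC(C)(C)[Si](C)(C)OC[C@H](C)C(=C=O)/C(O[Si](C(C)C)(C(C)C)C(C)C)=C(C)\C(=C)[C@H](C)[C@@H](C)O[Si](C)(C)C(C)(C)C | intermediate (not isolated)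
21 | 2-[(2R)-1-(TBSO)propan-2-yl]-5-[(2S,3R)-3-(TBSO)butan-2-yl]-4-methyl-3-(TIPSO)phenol | CC(C)(C)[Si](C)(C)OC[C@H](C)c1c(O[Si](C(C)C)(C(C)C)C(C)C)c(C)c([C@H](C)[C@@H](C)O[Si](C)(C)C(C)(C)C)cc1O | intermediate
22 | 3-[(2R)-1-(TBSO)propan-2-yl]-6-[(2S,3R)-3-(TBSO)butan-2-yl]-2-hydroxy-5-methyl-4-(TIPSO)benzaldehyde | CC(C)(C)[Si](C)(C)OC[C@H](C)c1c(O[Si](C(C)C)(C(C)C)C(C)C)c(C)c([C@H](C)[C@@H](C)O[Si](C)(C)C(C)(C)C)c(C=O)c1O | intermediate
23 | 3-[(2R)-1-(TBSO)propan-2-yl]-6-[(2S,3R)-3-(TBSO)butan-2-yl]-5-methyl-2,4-bis(TIPSO)benzaldehyde | CC(C)(C)[Si](C)(C)OC[C@H](C)c1c(O[Si](C(C)C)(C(C)C)C(C)C)c(C)c([C@H](C)[C@@H](C)O[Si](C)(C)C(C)(C)C)c(C=O)c1O[Si](C(C)C)(C(C)C)C(C)C | intermediate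
24 | 3-[(2R)-1-(TBSO)propan-2-yl]-6-[(2S,3R)-3-(TBSO)butan-2-yl]-5-methyl-2,4-bis(TIPSO)benzoic acid | CC(C)(C)[Si](C)(C)OC[C@H](C)c1c(O[Si](C(C)C)(C(C)C)C(C)C)c(C)c([C@H](C)[C@@H](C)O[Si](C)(C)C(C)(C)C)c(C(=O)O)c1O[Si](C(C)C)(C(C)C)C(C)C | intermediate
25 | 3-[(2R)-1-hydroxypropan-2-yl]-6-[(2S,3R)-3-hydroxybutan-2-yl]-5-methyl-2,4-bis(TIPSO)benzoic acid | OC[C@H](C)c1c(O[Si](C(C)C)(C(C)C)C(C)C)c(C)c([C@H](C)[C@@H](C)O)c(C(=O)O)c1O[Si](C(C)C)(C(C)C)C(C)C | intermediate (not isolated)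
26 | (3R,4S)-7-[(2R)-1-hydroxypropan-2-yl]-3,4,5-trimethyl-6,8-bis(TIPSO)isochroman-1-one | OC[C@H](C)c1c(O[Si](C(C)C)(C(C)C)C(C)C)c(C)c2c(c1O[Si](C(C)C)(C(C)C)C(C)C)C(=O)O[C@H](C)[C@H]2C | intermediate
27 | (2R)-2-[(3R,4S)-3,4,5-trimethyl-1-oxo-6,8-bis(TIPSO)isochroman-7-yl]propanal | O=C[C@H](C)c1c(O[Si](C(C)C)(C(C)C)C(C)C)c(C)c2c(c1O[Si](C(C)C)(C(C)C)C(C)C)C(=O)O[C@H](C)[C@H]2C | intermediate
28 | (3R,4S)-7-[(2S)-but-3-yn-2-yl]-3,4,5-trimethyl-6,8-bis(TIPSO)isochroman-1-one | C#C[C@H](C)c1c(O[Si](C(C)C)(C(C)C)C(C)C)c(C)c2c(c1O[Si](C(C)C)(C(C)C)C(C)C)C(=O)O[C@H](C)[C@H]2C | intermediate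
29 | lithium (3S)-3-[(3R,4S)-3,4,5-trimethyl-1-oxo-6,8-bis(TIPSO)isochroman-7-yl]but-1-yn-1-ide | [Li]C#C[C@H](C)c1c(O[Si](C(C)C)(C(C)C)C(C)C)c(C)c2c(c1O[Si](C(C)C)(C(C)C)C(C)C)C(=O)O[C@H](C)[C@H]2C | intermediate (not isolated)
30 | lithium (3S)-3-[(3R,4S)-3,4,5-trimethyl-1-oxo-6,8-bis(TIPSO)isochroman-7-yl]but-1-yn-1-olate | [Li]OC#C[C@H](C)c1c(O[Si](C(C)C)(C(C)C)C(C)C)c(C)c2c(c1O[Si](C(C)C)(C(C)C)C(C)C)C(=O)O[C@H](C)[C@H]2C | intermediate (not isolated)
31 | (3R,4S)-3,4,5-trimethyl-6,8-bis(TIPSO)-7-[(2S)-4-(TIPSO)but-3-yn-2-yl]isochroman-1-one | CC(C)[Si](C(C)C)(C(C)C)OC#C[C@H](C)c1c(O[Si](C(C)C)(C(C)C)C(C)C)c(C)c2c(c1O[Si](C(C)C)(C(C)C)C(C)C)C(=O)O[C@H](C)[C@H]2C | intermediate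
32 | (3R,4S)-7-[(1R)-1-{3-[(3S,4R)-4-(TBSO)-3-methylpent-1-en-2-yl]-3-methyl-4-oxo-2-(TIPSO)cyclobut-1-en-1-yl}ethyl]-3,4,5-trimethyl-6,8-bis(TIPSO)isochroman-1-one (both epimers at the quaternary carbon) | O=C1C([C@H](C)c2c(O[Si](C(C)C)(C(C)C)C(C)C)c(C)c3c(c2O[Si](C(C)C)(C(C)C)C(C)C)C(=O)O[C@H](C)[C@H]3C)=C(O[Si](C(C)C)(C(C)C)C(C)C)C1(C)C(=C)[C@H](C)[C@@H](C)O[Si](C)(C)C(C)(C)C | intermediate (not isolated)
33 | (3R,4S)-7-[(2R,4E,7S,8R)-8-(TBSO)-5,7-dimethyl-6-methylidene-3-(oxomethylidene)-4-(TIPSO)non-4-en-2-yl]-3,4,5-trimethyl-6,8-bis(TIPSO)isochroman-1-one (dienylketene, ketene and vinyl arms cis) | O=C=C([C@H](C)c1c(O[Si](C(C)C)(C(C)C)C(C)C)c(C)c2c(c1O[Si](C(C)C)(C(C)C)C(C)C)C(=O)O[C@H](C)[C@H]2C)/C(O[Si](C(C)C)(C(C)C)C(C)C)=C(C)\C(=C)[C@H](C)[C@@H](C)O[Si](C)(C)C(C)(C)C | intermediate (not isolated)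
34 | (3R,4S)-7-[(1S)-1-{4-[(2S,3R)-3-(TBSO)butan-2-yl]-6-hydroxy-3-methyl-2-(TIPSO)phenyl}ethyl]-3,4,5-trimethyl-6,8-bis(TIPSO)isochroman-1-one | Oc1cc([C@H](C)[C@@H](C)O[Si](C)(C)C(C)(C)C)c(C)c(O[Si](C(C)C)(C(C)C)C(C)C)c1[C@H](C)c1c(O[Si](C(C)C)(C(C)C)C(C)C)c(C)c2c(c1O[Si](C(C)C)(C(C)C)C(C)C)C(=O)O[C@H](C)[C@H]2C | intermediate
35 | (3R,4S)-7-[(1S)-1-{4-[(2S,3R)-3-(TBSO)butan-2-yl]-5-formyl-6-hydroxy-3-methyl-2-(TIPSO)phenyl}ethyl]-3,4,5-trimethyl-6,8-bis(TIPSO)isochroman-1-one | Oc1c(C=O)c([C@H](C)[C@@H](C)O[Si](C)(C)C(C)(C)C)c(C)c(O[Si](C(C)C)(C(C)C)C(C)C)c1[C@H](C)c1c(O[Si](C(C)C)(C(C)C)C(C)C)c(C)c2c(c1O[Si](C(C)C)(C(C)C)C(C)C)C(=O)O[C@H](C)[C@H]2C | intermediate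
36 | (3R,4S)-7-[(1S)-1-{3-formyl-2,6-dihydroxy-4-[(2S,3R)-3-hydroxybutan-2-yl]-5-methylphenyl}ethyl]-6,8-dihydroxy-3,4,5-trimethylisochroman-1-one | Oc1c(C=O)c([C@H](C)[C@@H](C)O)c(C)c(O)c1[C@H](C)c1c(O)c(C)c2c(c1O)C(=O)O[C@H](C)[C@H]2C | intermediate (not isolated)
37 | dicitrinone H, (3R,4S)-6,8-dihydroxy-7-[(1R)-1-[(3R,4S)-6-hydroxy-3,4,5-trimethyl-8-oxo-4,8-dihydro-3H-isochromen-7-yl]ethyl]-3,4,5-trimethylisochroman-1-one | CC1=C2C(=CO[C@H](C)[C@H]2C)C(=O)C([C@H](C)c2c(O)c(C)c3c(c2O)C(=O)O[C@H](C)[C@H]3C)=C1O | target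

**Summary**

Total step count: 19. Longest linear sequence: 17 steps (steps 1 to 6 and 9 to 19, from (R)-but-3-yn-2-ol); the linchpin branch (steps 7 and 8) joins at step 9, and diazo enone 13 is used again at step 17.

Steps most likely to fail:

Step 17 (key step). The bimolecular capture of the short-lived vinylketene at an alkyne carbon that sits between two ortho silyloxy groups may be outrun by ketene dimerization. The aryl lactone of 31 also competes for the light, so conversion may stall or photodegradation may set in. The fallback sets out from 13 and 31 and comes back at 34; it generates the ketene thermally in the dark. Irradiation of 13 alone in aqueous THF (Wolff rearrangement with capture by water) should give (4S,5R)-5-(TBSO)-2,4-dimethyl-3-methylidenehexanoic acid F1 as both C2 epimers, both of which are usable. 1-Chloro-N,N,2-trimethylprop-1-en-1-amine in CH2Cl2 converts it into (4S,5R)-5-(TBSO)-2,4-dimethyl-3-methylidenehexanoyl chloride F2. Slow addition of F2 to 31 and Et3N in toluene at 25 °C releases vinylketene 18 by dehydrochlorination at a low stationary concentration, so the [2+2] adduct 32 can accumulate. Heating at 80 to 110 °C then completes ring opening and electrocyclization to 34.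

Step 16. Oxygen transfer from the peroxide to the hindered acetylide may stall, or the peroxide and tert-butoxide may attack the lactone and aryl silyl ethers during the warm-up. The fallback sets out from 28 and comes back at 31; it installs the oxygen by umpolung of the alkyne. PhI(OH)OTs in CH2Cl2 should convert 28 into phenyl{(3R)-3-[(3R,4S)-3,4,5-trimethyl-1-oxo-6,8-bis(TIPSO)isochroman-7-yl]but-1-yn-1-yl}iodonium 4-methylbenzenesulfonate F3. Catalytic CuOTf in MeCN turns it into (3S)-3-[(3R,4S)-3,4,5-trimethyl-1-oxo-6,8-bis(TIPSO)isochroman-7-yl]but-1-yn-1-yl 4-methylbenzenesulfonate F4 with loss of iodobenzene. MeLi (1 equiv, DME, −78 °C) attacks sulfur and releases ynolate 30, which i-Pr3SiCl silylates on oxygen to 31. Competing addition of MeLi to the lactone is a residual risk of this fallback.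

Step 15. Enolization of the α-aryl aldehyde by carbonate in methanol would erode the bridging stereocenter, and methoxide may open the lactone or cleave aryl silyl ethers. The fallback sets out from 27 and comes back at 28; it avoids protic base. Ramirez olefination (CBr4, PPh3, Zn, CH2Cl2, 0 °C) should give (3R,4S)-7-[(2S)-4,4-dibromobut-3-en-2-yl]-3,4,5-trimethyl-6,8-bis(TIPSO)isochroman-1-one F5. NaN(SiMe3)2 (THF, −78 °C) eliminates HBr to (3R,4S)-7-[(2R)-4-bromobut-3-yn-2-yl]-3,4,5-trimethyl-6,8-bis(TIPSO)isochroman-1-one F6 (descriptor changes by priority only). Bromine–magnesium exchange with i-PrMgCl·LiCl at −40 °C and protonation with aq. NH4Cl then give 28.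

Further compounds
F1 | step 17 | (4S,5R)-5-(TBSO)-2,4-dimethyl-3-methylidenehexanoic acid (C2 epimers) | OC(=O)C(C)C(=C)[C@H](C)[C@@H](C)O[Si](C)(C)C(C)(C)C
F2 | step 17 | (4S,5R)-5-(TBSO)-2,4-dimethyl-3-methylidenehexanoyl chloride (C2 epimers) | ClC(=O)C(C)C(=C)[C@H](C)[C@@H](C)O[Si](C)(C)C(C)(C)C
F3 | step 16 | phenyl{(3R)-3-[(3R,4S)-3,4,5-trimethyl-1-oxo-6,8-bis(TIPSO)isochroman-7-yl]but-1-yn-1-yl}iodonium 4-methylbenzenesulfonate | Cc1ccc(cc1)S(=O)(=O)[O-].c1ccccc1[I+]C#C[C@H](C)c1c(O[Si](C(C)C)(C(C)C)C(C)C)c(C)c2c(c1O[Si](C(C)C)(C(C)C)C(C)C)C(=O)O[C@H](C)[C@H]2C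
F4 | step 16 | (3S)-3-[(3R,4S)-3,4,5-trimethyl-1-oxo-6,8-bis(TIPSO)isochroman-7-yl]but-1-yn-1-yl 4-methylbenzenesulfonate | Cc1ccc(cc1)S(=O)(=O)OC#C[C@H](C)c1c(O[Si](C(C)C)(C(C)C)C(C)C)c(C)c2c(c1O[Si](C(C)C)(C(C)C)C(C)C)C(=O)O[C@H](C)[C@H]2C
F5 | step 15 | (3R,4S)-7-[(2S)-4,4-dibromobut-3-en-2-yl]-3,4,5-trimethyl-6,8-bis(TIPSO)isochroman-1-one | BrC(Br)=C[C@H](C)c1c(O[Si](C(C)C)(C(C)C)C(C)C)c(C)c2c(c1O[Si](C(C)C)(C(C)C)C(C)C)C(=O)O[C@H](C)[C@H]2C
F6 | step 15 | (3R,4S)-7-[(2R)-4-bromobut-3-yn-2-yl]-3,4,5-trimethyl-6,8-bis(TIPSO)isochroman-1-one | BrC#C[C@H](C)c1c(O[Si](C(C)C)(C(C)C)C(C)C)c(C)c2c(c1O[Si](C(C)C)(C(C)C)C(C)C)C(=O)O[C@H](C)[C@H]2C
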